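All runs were generated by integration from invented constants; scatter was added.

48.3 % of the solid substrate gone by 8.00 min in the north-east run stands there as double product.

| flask | solid substrate | reagent | remark | time |
|---|---|---|---|---|
| north-east | 0.30 M | 0.60 M | run made earlier |  |
| south-east | 0.30 M | 1.4 M | run made earlier |  |
| flask | 0.30 M | 0.900 M |  | 12 min |

| run | time / min | double product / % | solid substrate / % |
|---|---|---|---|
| north-east | 0.833 | 0.6 | 95.2 |
| north-east | 2.50 | 3.1 | 89.5 |
| north-east | 5.00 | 7.9 | 82.2 |
| north-east | 8.00 | 12.7 | 73.7 |
| south-east | 0.833 | 1.4 | 93.7 |
| south-east | 2.50 | 7.7 | 83.9 |
| south-east | 5.00 | 12.9 | 70.7 |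
| south-east | 8.00 | 15.7 | 55.3 |

(readings scatter by 0.3 percentage points)

- as a solid, counted per litre of solution: solid substrate
- at the start none of the solid substrate is in solution

- equivalents of reagent to solid substrate, everything else as given, that leave most double product at 12 min
- the amount of double product then, in percent of the solid substrate charged
- the amount of double product with the amounts as given

What does that number say? Follow one molecule: once it has left the solid, that is its chance of being found as double product. At the same time in the south-east run, with more reagent, the chance is lower, at 35.1 %.

What do you take to set this chance? I assume exposure, [reagent] times time, as charged: 288 M·s in the north-east run, 672 M·s in the south-east run, and 648 M·s in the flask.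

Isn't that weak, since [reagent] falls during a run? Yes, so this is a rough reckoning.

What follows for the flask? Interpolating on exposure gives 35.9 %, the keep share, or overall selectivity to double product.

And how much solid substrate goes? From 2.50 min to 8.00 min the readings of solid substrate fall steadily, at a fraction 0.0287 min⁻¹ in the north-east run and 0.0520 min⁻¹ in the south-east run. Interpolating on [reagent] and carrying that fall on to 12 min, I estimate that 48.2 % of the solid substrate goes in the flask, so I expect 17.3 % double product in the flask.

The forecast for the flask is a little higher than my estimate, at 17.8 %, and puts the best yield, 18.1 %, at 3.5 equiv. Its ground: “More reagent feeds double product faster but also destroys it faster”.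

The simulation gives 18.4 % for the flask, and 18.7 % at 3.58 equiv.

    solid substrate ⇌ starting material, rate k1*(cs1 - [starting material]) while solid is left; crystals form when [starting material] > cs1 (solubility = 12.0 mM, k = 0.0550 s⁻¹)
    reagent + double product → triple product (k = 0.00400 M⁻¹ s⁻¹)
    reagent + first product → double product (k = 0.0170 M⁻¹ s⁻¹)
    starting material + reagent → first product (k = 0.0310 M⁻¹ s⁻¹)

At 12.0 min the flask's double product has a half-life of 5.0 min towards triple product, shorter than the 12 min run. The flask then holds 18.4 % double product beside 21.9 % triple product, a keep share of 37.8 % against the carried 35.9 %. What would make the forecast of 17.8 % wrong is a different flask: with all else held, the flask's double product moves by 5 points at 0.236 M or 0.412 M of solid substrate, or at a time of 6.68 min or 27.4 min.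

A neighbour flask charged with 0.12 M of solid substrate has the same exposure, 648 M·s, and 0 % solid substrate at 12.0 min, so the keep share gives 35.9 % double product. The computed amount is 40.3 %.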